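**Assumption (remark on the chemistry):** (S)-β-citronellene, (S)-2-methylbutan-1-ol and ethyl (R)-3-hydroxybutanoate are taken as commercial in high enantiomeric purity. The 3-acyl and 3-formyl pyrandiones are tautomeric mixtures and are drawn in the enol form used in the target SMILES.

## Retrosynthetic overview

1. Target 21 ⇐ tert-butyl ester 20 ⇐ the bond between the side-chain ketone carbon (C9) and its CH2 (C8): Rh-catalysed anti-Markovnikov hydroacylation of the terminal vinyl group of triene ester 12 with 3-formyl lactone 19.
2. Enabling feature: in the dihydropyranone ring the C4 enol O–H sits on the C3=C4 double bond next to the exocyclic carbonyl carbon on C3 (a salicylaldehyde-like O–C=C–CHO array), so O4 and the formyl carbon can hold Rh in a five-membered acyl-metal chelate.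
3. 12 ⇐ E1cB dehydration of α-aldol 10 from β,γ-unsaturated ester 7 and (S)-2-methylbutanal 9; 7 ⇐ deconjugative Knoevenagel–Doebner reaction of aldehyde 3 ⇐ ozonolysis of (S)-β-citronellene 1 (its vinyl group, C3 methyl centre and C4–C6 all end up in the target chain).
4. 19 ⇐ C3 formylation of lactone 17 ⇐ Claisen condensation of ethyl (R)-3-hydroxybutanoate 13 with tert-butyl acetate 14.
5. Ring order: the dihydropyranone, the only ring, is closed by lactonisation in step 8, before the coupling; the key step closes no ring.

Key step: step 10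

## Route

**Step 1**
Reactants: 1 (S)-β-citronellene
Product: 3 (S)-4-methylhex-5-enal, via secondary ozonide 2 (not isolated)
Conditions: O3 (1.0 equiv, Sudan III end-point), CH2Cl2, −78 °C; then PPh3, −78 °C → rt
Reagents that add atoms: ozone, O=[O+][O-]
Why: Ozone should cleave the electron-rich trisubstituted C6=C7 bond much faster than the monosubstituted vinyl group (chemoselective ozonolysis with reductive work-up), and the C3 stereocentre is remote from the reacting site.

**Step 2**
Reactants: 3 (S)-4-methylhex-5-enal; 4 malonic acid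
Product: 6 (S,E)-6-methylocta-3,7-dienoic acid, via alkylidenemalonic acid 5 (not isolated)
Conditions: N-methylmorpholine (solvent and base), 95 °C
Reagents that add atoms: none
Why: Knoevenagel–Doebner condensation under tertiary-amine conditions should pass through alkylidenemalonic acid 5, which isomerises to the β,γ-unsaturated malonic acid before decarboxylation, so that the alk-3-enoic acid forms with the thermodynamically preferred E geometry and the stereocentre is untouched.

**Step 3**
Reactants: 6 (S,E)-6-methylocta-3,7-dienoic acid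
Product: 7 tert-butyl (S,E)-6-methylocta-3,7-dienoate
Conditions: Cl3CC(=NH)OtBu, BF3·OEt2 (cat.), cyclohexane/CH2Cl2, rt
Reagents that add atoms: tert-butyl 2,2,2-trichloroacetimidate, CC(C)(C)OC(=N)C(Cl)(Cl)Cl
Why: Acid-catalysed O-alkylation of the carboxylic acid by the trichloroacetimidate (tert-butyl ester formation) avoids base and so should not move the β,γ-double bond into conjugation.

**Step 4**
Reactants: 8 (S)-2-methylbutan-1-ol
Product: 9 (S)-2-methylbutanal
Conditions: TEMPO (cat.), KBr (cat.), aq. NaOCl, NaHCO3, CH2Cl2/H2O, 0 °C; distilled and used at once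
Reagents that add atoms: none
Why: Nitroxyl-catalysed hypochlorite oxidation of a primary alcohol stops at the aldehyde and is run cold and buffered so that the α-stereocentre should not enolise.

**Step 5**
Reactants: 7 tert-butyl (S,E)-6-methylocta-3,7-dienoate; 9 (S)-2-methylbutanal
Product: 10 tert-butyl (3E,6S)-2-[(2S)-1-hydroxy-2-methylbutyl]-6-methylocta-3,7-dienoate (mixture of epimers at C2 and C1′)
Conditions: LDA, THF, −78 °C; then 9, −78 °C; aq. NH4Cl
Reagents that add atoms: none
Why: The lithium dienolate of a β,γ-unsaturated ester should add to the aldehyde through its α-carbon (kinetic aldol addition) faster than it enolises 9, the E double bond is kept, and the two new centres need no control because step 6 removes both.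

**Step 6**
Reactants: 10 tert-butyl (3E,6S)-2-[(2S)-1-hydroxy-2-methylbutyl]-6-methylocta-3,7-dienoate
Product: 12 tert-butyl (2E,3E,6S)-6-methyl-2-[(2S)-2-methylbutylidene]octa-3,7-dienoate, via mesylate 11 (not isolated)
Conditions: MsCl, Et3N, CH2Cl2, 0 °C; then DBU, 0 °C → rt
Reagents that add atoms: none
Why: Mesylation and base-induced E1cB elimination through the planar dienolate should give the 2E alkene, because the sec-butyl group avoids the in-plane ester enolate oxygens and lies on the side of the C3–H, which is also the thermodynamically preferred (tiglate-type) arrangement.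

**Step 7**
Reactants: 13 ethyl (R)-3-hydroxybutanoate; 14 tert-butyl acetate
Product: 15 tert-butyl (R)-5-hydroxy-3-oxohexanoate
Conditions: LDA (4 equiv), 14 (4 equiv), THF, −78 °C; then 13, −78 → −30 °C; aq. NH4Cl
Reagents that add atoms: none
Why: Crossed Claisen condensation of the ester with excess lithium enolate of tert-butyl acetate, the hydroxyl being carried as its lithium alkoxide, gives the β-keto ester without touching the carbinol stereocentre.

**Step 8**
Reactants: 15 tert-butyl (R)-5-hydroxy-3-oxohexanoate
Product: 17 (R)-4-hydroxy-6-methyl-5,6-dihydro-2H-pyran-2-one, via hydroxy keto acid 16 (not isolated)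
Conditions: TFA, CH2Cl2, rt
Reagents that add atoms: none
Why: Acidolysis of the tert-butyl ester followed by acid-catalysed 6-exo-trig lactonisation of the δ-hydroxy β-keto acid should close the dihydropyranone, which enolises to the 4-hydroxy form; C6 keeps its configuration because its C–O bond is not broken.

**Step 9**
Reactants: 17 (R)-4-hydroxy-6-methyl-5,6-dihydro-2H-pyran-2-one
Product: 19 (R)-4-hydroxy-6-methyl-2-oxo-5,6-dihydro-2H-pyran-3-carbaldehyde, via enaminone 18 (not isolated)
Conditions: Me2NCH(OMe)2, THF, rt; then 2 M aq. HCl, THF, 40 °C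
Reagents that add atoms: N,N-dimethylformamide dimethyl acetal, COC(OC)N(C)C; water, O
Why: Aminomethylenation of the cyclic 1,3-dicarbonyl at C3 with the amide acetal and acid hydrolysis of the resulting vinylogous amide is the standard formylation of 4-hydroxycoumarin-type and cyclohexane-1,3-dione-type enols and leaves C6 untouched.

**Step 10**
Reactants: 12 tert-butyl (2E,3E,6S)-6-methyl-2-[(2S)-2-methylbutylidene]octa-3,7-dienoate; 19 (R)-4-hydroxy-6-methyl-2-oxo-5,6-dihydro-2H-pyran-3-carbaldehyde
Product: 20 tert-butyl (2E,3E,6R)-9-[(6R)-4-hydroxy-6-methyl-2-oxo-5,6-dihydro-2H-pyran-3-yl]-6-methyl-2-[(2S)-2-methylbutylidene]-9-oxonon-3-enoate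
Conditions: [Rh(cod)OMe]2 (2.5 mol %), P(O-2,4-tBu2C6H3)3 (10 mol %), THF, 60 °C, 19 (1.3 equiv) added slowly
Reagents that add atoms: none
Why: Proposed new method: the Rh(I) enolate formed at the C4–OH of 19 should add the neighbouring formyl C–H oxidatively to give a five-membered O,C-chelated acyl–Rh(III) hydride, the vinyl group of 12 should insert into Rh–H with the metal at the terminal carbon, and C–C reductive elimination followed by protonolysis by a further molecule of 19 should release 20. The closest known reaction type is the Rh-catalysed, chelation-assisted intermolecular hydroacylation of terminal alkenes with salicylaldehydes, which is linear-selective with bulky monodentate P(III) ligands; the extension is the replacement of the phenol by the enol of a cyclic 2-formyl-1,3-dicarbonyl compound, whose O–C=C–CHO array has the same geometry. No ring is closed and no stereocentre is created: the three stereocentres and both C=C geometries come from 12 and 19, and only the CIP descriptor at C6 changes (S to R) because the vinyl group becomes a saturated chain. The step needs chemoselectivity for the monosubstituted vinyl group over the dienoate, which the trisubstituted and 1,2-disubstituted, ester-deactivated C=C bonds should secure, and anti-Markovnikov regioselectivity, which the bulky ligand and the allylic methyl branch should secure; the same bias against the branched Rh alkyl should keep β-hydride elimination away from the C6–H and so preserve that centre. Decarbonylation should be held back by the chelate, which keeps the acyl group bound until the alkene has inserted.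

**Step 11**
Reactants: 20 tert-butyl (2E,3E,6R)-9-[(6R)-4-hydroxy-6-methyl-2-oxo-5,6-dihydro-2H-pyran-3-yl]-6-methyl-2-[(2S)-2-methylbutylidene]-9-oxonon-3-enoate
Product: 21 (2E,3E,6R)-9-[(6R)-4-hydroxy-6-methyl-2-oxo-5,6-dihydro-2H-pyran-3-yl]-6-methyl-2-[(2S)-2-methylbutylidene]-9-oxonon-3-enoic acid
Conditions: TFA/CH2Cl2 (1:4), 0 °C → rt
Reagents that add atoms: none
Why: Acidolysis of the tert-butyl ester (AAL1, loss of 2-methylpropene) unmasks the carboxylic acid under conditions that the acid-stable acylpyrandione, the dienoic acid and the three stereocentres should tolerate.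

## Compound list

1 | (S)-β-citronellene [(S)-3,7-dimethylocta-1,6-diene] | C=C[C@@H](C)CCC=C(C)C | starting material
2 | 3,3-dimethyl-5-[(3S)-3-methylpent-4-en-1-yl]-1,2,4-trioxolane (secondary ozonide) | C=C[C@@H](C)CCC1OOC(C)(C)O1 | intermediate
3 | (S)-4-methylhex-5-enal | C=C[C@@H](C)CCC=O | intermediate
4 | malonic acid | OC(=O)CC(=O)O | starting material
5 | 2-[(4S)-4-methylhex-5-en-1-ylidene]propanedioic acid | C=C[C@@H](C)CCC=C(C(=O)O)C(=O)O | intermediate
6 | (S,E)-6-methylocta-3,7-dienoic acid | C=C[C@@H](C)C/C=C/CC(=O)O | intermediate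
7 | tert-butyl (S,E)-6-methylocta-3,7-dienoate | C=C[C@@H](C)C/C=C/CC(=O)OC(C)(C)C | intermediate
8 | (S)-2-methylbutan-1-ol | CC[C@H](C)CO | starting material
9 | (S)-2-methylbutanal | CC[C@H](C)C=O | intermediate
10 | tert-butyl (3E,6S)-2-[(2S)-1-hydroxy-2-methylbutyl]-6-methylocta-3,7-dienoate (epimers at C2 and C1′) | CC[C@H](C)C(O)C(/C=C/C[C@H](C)C=C)C(=O)OC(C)(C)C | intermediate
11 | mesylate of 10 | CC[C@H](C)C(OS(C)(=O)=O)C(/C=C/C[C@H](C)C=C)C(=O)OC(C)(C)C | intermediate
12 | tert-butyl (2E,3E,6S)-6-methyl-2-[(2S)-2-methylbutylidene]octa-3,7-dienoate | CC[C@H](C)/C=C(\C=C\C[C@H](C)C=C)C(=O)OC(C)(C)C | intermediate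
13 | ethyl (R)-3-hydroxybutanoate | C[C@@H](O)CC(=O)OCC | starting material
14 | tert-butyl acetate | CC(=O)OC(C)(C)C | starting material
15 | tert-butyl (R)-5-hydroxy-3-oxohexanoate | C[C@@H](O)CC(=O)CC(=O)OC(C)(C)C | intermediate
16 | (R)-5-hydroxy-3-oxohexanoic acid | C[C@@H](O)CC(=O)CC(=O)O | intermediate
17 | (R)-4-hydroxy-6-methyl-5,6-dihydro-2H-pyran-2-one | C[C@@H]1CC(O)=CC(=O)O1 | intermediate
18 | (R)-3-[(dimethylamino)methylidene]-6-methyloxane-2,4-dione | CN(C)C=C1C(=O)C[C@@H](C)OC1=O | intermediate
19 | (R)-4-hydroxy-6-methyl-2-oxo-5,6-dihydro-2H-pyran-3-carbaldehyde | O=CC1=C(O)C[C@@H](C)OC1=O | intermediate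
20 | tert-butyl (2E,3E,6R)-9-[(6R)-4-hydroxy-6-methyl-2-oxo-5,6-dihydro-2H-pyran-3-yl]-6-methyl-2-[(2S)-2-methylbutylidene]-9-oxonon-3-enoate | CC[C@H](C)/C=C(\C=C\C[C@H](C)CCC(=O)C1=C(O)C[C@@H](C)OC1=O)C(=O)OC(C)(C)C | intermediate
21 | (2E,3E,6R)-9-[(6R)-4-hydroxy-6-methyl-2-oxo-5,6-dihydro-2H-pyran-3-yl]-6-methyl-2-[(2S)-2-methylbutylidene]-9-oxonon-3-enoic acid | CC[C@H](C)/C=C(\C=C\C[C@H](C)CCC(=O)C1=C(O)C[C@@H](C)OC1=O)C(=O)O | target

## Step count and risks

Total step count: 11. Longest linear sequence: 7 steps (1, 2, 3, 5, 6, 10, 11).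

**Step 10 (proposed new method).** Four processes could defeat it:
- the catalyst may rest as an unreactive six-membered O,O-chelate of the formyl-dione or of the triketone product, so that C–H activation does not turn over;
- decarbonylation of the acyl rhodium hydride may consume 19;
- reversible branched insertion with chain walking may move the terminal double bond and erode the C6 centre;
- the hydride may add to the dienoate instead.

The fallback uses known chemistry and sets out from triene ester 12. Linear-selective hydroformylation (Rh(acac)(CO)2, BIPHEPHOS, CO/H2, toluene, 60 °C) should give tert-butyl (2E,3E,6R)-6-methyl-2-[(2S)-2-methylbutylidene]-9-oxonon-3-enoate F1. Pinnick oxidation (NaClO2, NaH2PO4, 2-methyl-2-butene, tBuOH/H2O) should give (4R,6E,8E,10S)-8-(tert-butoxycarbonyl)-4,10-dimethyldodeca-6,8-dienoic acid F2. Coupling of F2 with lactone 17 (DCC, DMAP, CH2Cl2, rt) should give the enol ester (R)-6-methyl-2-oxo-5,6-dihydro-2H-pyran-4-yl (4R,6E,8E,10S)-8-(tert-butoxycarbonyl)-4,10-dimethyldodeca-6,8-dienoate F3. Under the same DMAP conditions F3 should undergo the Fries-type O→C acyl migration to C3 and so come back to the route at 20. In this variant the ketone–CH2 bond is made in the hydroformylation and the fragments are joined at the ring.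

**Step 6.** The E1cB elimination may discriminate poorly between the 2E and 2Z alkenes, or the base may deconjugate the dienoate and epimerise the sec-butyl methine. The fallback replaces elimination by a stereospecific cross-coupling and sets out from aldehydes 9 and 3.
- Wittig reaction of 9 with the bromo ylide made in the flask from tert-butyl (triphenylphosphoranylidene)acetate and NBS (CH2Cl2, −20 °C, then K2CO3) should give tert-butyl (S,Z)-2-bromo-4-methylhex-2-enoate F4.
- One-pot nonaflation–elimination of 3 (nonafluorobutanesulfonyl fluoride, phosphazene base, DMF) should give (S)-4-methylhex-5-en-1-yne F5.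
- Copper-catalysed anti-Markovnikov protoboration of the alkyne (CuCl, Xantphos, NaOtBu, B2pin2, MeOH, THF) should give (S,E)-4,4,5,5-tetramethyl-2-(4-methylhexa-1,5-dien-1-yl)-1,3,2-dioxaborolane F6.
- Suzuki–Miyaura coupling of F4 with F6 (Pd(dppf)Cl2, K3PO4, THF/H2O) should proceed with retention at both alkenes and come back to the route at 12.

**Step 9.** Aqueous hydrolysis of the enaminone may open the lactone or deformylate the tricarbonyl by retro-Claisen cleavage, and the very acidic, polar aldehyde may be lost on work-up. The fallback sets out from lactone 17 and introduces the formyl group electrophilically. Vilsmeier–Haack chloroformylation (POCl3, DMF, 0 °C → rt) should give (R)-4-chloro-6-methyl-2-oxo-5,6-dihydro-2H-pyran-3-carbaldehyde F7. Addition–elimination of water at C4 (NaOAc, aqueous dioxane, rt) should restore the enol and come back to the route at 19.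

## Further compounds

F1 | step 10 | tert-butyl (2E,3E,6R)-6-methyl-2-[(2S)-2-methylbutylidene]-9-oxonon-3-enoate | CC[C@H](C)/C=C(\C=C\C[C@H](C)CCC=O)C(=O)OC(C)(C)C
F2 | step 10 | (4R,6E,8E,10S)-8-(tert-butoxycarbonyl)-4,10-dimethyldodeca-6,8-dienoic acid | CC[C@H](C)/C=C(\C=C\C[C@H](C)CCC(=O)O)C(=O)OC(C)(C)C
F3 | step 10 | (R)-6-methyl-2-oxo-5,6-dihydro-2H-pyran-4-yl (4R,6E,8E,10S)-8-(tert-butoxycarbonyl)-4,10-dimethyldodeca-6,8-dienoate | CC[C@H](C)/C=C(\C=C\C[C@H](C)CCC(=O)OC1=CC(=O)O[C@H](C)C1)C(=O)OC(C)(C)C
F4 | step 6 | tert-butyl (S,Z)-2-bromo-4-methylhex-2-enoate | CC[C@H](C)/C=C(\Br)C(=O)OC(C)(C)C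
F5 | step 6 | (S)-4-methylhex-5-en-1-yne | C#CC[C@H](C)C=C
F6 | step 6 | (S,E)-4,4,5,5-tetramethyl-2-(4-methylhexa-1,5-dien-1-yl)-1,3,2-dioxaborolane | CC1(C)OB(/C=C/C[C@H](C)C=C)OC1(C)C
F7 | step 9 | (R)-4-chloro-6-methyl-2-oxo-5,6-dihydro-2H-pyran-3-carbaldehyde | O=CC1=C(Cl)C[C@@H](C)OC1=O
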